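The product here is chains, and the length you asked for is monomer in chains divided by chains begun, so I reckon the two apart. You wanted a quick number, so here is the problem and then my commitment.

| flask | free monomer | transfer agent | initiator | impurity | remark | time |
|---|---|---|---|---|---|---|
| alder | 19 mM | 0.19 mM | 0.47 mM | 26 µM | run made earlier |  |
| cedar | 19 mM | 0.19 mM | 0.47 mM | 38 µM | run made earlier |  |
| elm | 19 mM | 0.19 mM | 0.94 mM | 51 µM | run made earlier |  |
| north-west | 19 mM | 0.190 mM | 0.47 mM | 51 µM |  | 5.0 min |
| south | 19 mM | 0.190 mM | 0.47 mM | 51 µM |  | 1.5 min |

- alder (time / min: monomer in chains / %, free monomer / %): 0.833: 37, 68; 1.50: 59, 43; 2.50: 76, 22; 3.00: 82, 18; 4.00: 97, 9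
- cedar (time / min: monomer in chains / %, free monomer / %): 0.833: 31, 74; 1.50: 54, 43; 2.50: 76, 25; 3.00: 84, 16; 4.00: 90, 10
- elm (time / min: monomer in chains / %, free monomer / %): 0.333: 16, 81; 1.00: 59, 41; 2.00: 91, 11; 3.00: 98, 3; 4.00: 98, 4

(scatter of a reading: 2 percentage points)

- the average divides the monomer in chains by the number of chains begun, living and dead together
- the earlier runs do not show the number of chains; that part of a forecast is a guess

1. which of the two ends with the longer chains by the average number of monomer units in a chain (chains begun, living or dead) ("neither" if they lie within 10%) (north-west / south / neither)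
2. average number of monomer units in a chain (chains begun, living or dead) at the end, north-west
3. average number of monomer units in a chain (chains begun, living or dead) at the end, south

The top of the fraction comes from the cedar run, which has your initiator charge and the closer impurity charge. Its free monomer falls pseudo-first-order, and you can read the slope between 1.50 min and 4.00 min:

k = ln(43% / 10%) / (4.00 min − 1.50 min) = 0.583 min⁻¹

Carried on to 5.0 min, that puts 94.4% of the free monomer into chains in north-west. For south at 1.5 min, I take cedar's reading at that time, 54%.

For the bottom, I allow one chain for each initiator the impurity leaves: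

c(initiator) − c(impurity) = 0.419 mM, the chain budget

The elm slope over the cedar slope reads 2.26, and the elm budget over the cedar budget is 2.06. I count no chains for the transfer agent, which is my guess, since the runs do not show the count. So:

north-west: 94.4% × 19 mM / 0.419 mM = 42.8

south: 54% × 19 mM / 0.419 mM = 24.5

The forecast you sent also picks north-west, but its numbers are lower than mine: 31 (23 to 55) for north-west and 18 (12 to 32) for south. We differ on the bottom of the fraction, where it says: “Chains are then about 0.55–0.6 and 0.5 mM”.

    free monomer + initiator → living end + monomer in chains (k = 2.80 M⁻¹ s⁻¹)
    free monomer + living end → monomer in chains + living end, rate k2*[living end]*[free monomer] (k = 26.0 M⁻¹ s⁻¹)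
    living end + transfer agent → dead chain (kL = 2.80 M⁻¹ s⁻¹)
    initiator + impurity → spent initiator (k = 1900 M⁻¹ s⁻¹)

The flask gives north-west, with 42.9 for north-west and 25.0 for south, so the forecast reads low by a factor of 1.38 in north-west. At 5.00 min in north-west, living end 0.368 mM and dead chain 0.0499 mM add up to 0.418 mM, against the budget of 0.419 mM. In the scheme, the transfer agent turns a living end into a dead chain. A neighbouring flask is north-west with 0.19 mM of initiator, so its budget is 0.139 mM. With 61.6% of the free monomer in chains, that gives 84.2. That neighbouring flask ends at 84.1.

The numbers in the tables come from a simulation with made-up constants, noise included.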